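**Retrosynthetic overview** (p-menthane numbering: C1 = ring C(CH3)Br, C2 = ring CHBr, C3, C4 = ring CH, C5, C6, C7 = ring methyl, C8 = side-chain CBr, C9 = CH2Br, C10 = side-chain CH3)
1. The four C–Br bonds come last: trans-diaxial Br2 addition to a C1=C2 alkene, and a C8–O–C9 oxirane of fixed configuration that is opened by bromide at C9 and then exchanged OH → Br at C8 with retention through a bromonium ion.
2. The cyclohexene, the only carbocycle, is closed at C5–C6 by a nickel-mediated allyl–alkyl coupling between a primary C5–Br and an allylic chloride C6H2=C1(C7)–C2HCl.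
3. Enabling feature: C1 carries methyl C7 and lies between C6H2 and C2, so with the ring open C6–C1(C7)–C2 is a 2-methylallyl unit. Its unsubstituted end C6 can reach C5 only through the six-membered ring (bonding at C2 would give a cyclobutane), the C2 configuration is irrelevant, and the double bond ends at C1=C2, the two ring carbons that must carry bromine.
4. The acyclic precursor comes from a prenyl group (ene-type chlorination) and a triol whose C8/C9 oxygens are held in a temporary dioxolane; C5 is a CH2OH turned into CH2Br.
5. The C4–C8 bond and both of its stereocentres come from one catalytic asymmetric Mukaiyama aldol of a thioester enolsilane with methyl pyruvate. Ring order: dioxolane (temporary, step 5) → cyclohexene (step 8) → oxirane (temporary, step 10).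

Key step: step 8

Assumption: 5-methylhex-4-enoic acid, 2-methylpropane-2-thiol, methyl pyruvate and the (R,R)-tBu-box ligand, 2,2'-(propane-2,2-diyl)bis[(4R)-4-tert-butyl-4,5-dihydro-1,3-oxazole], are taken as catalogue chemicals.

Step 1
Reactants: 1 5-methylhex-4-enoic acid; 2 2-methylpropane-2-thiol
Product: 3 S-tert-butyl 5-methylhex-4-enethioate
Conditions: DCC, DMAP (cat.), CH2Cl2, 0 °C to 23 °C
Reagents that add atoms: none
Why: Steglich-type thioesterification, in which the carbodiimide activates the acid and DMAP passes the acyl group to the thiol; no stereocentre is involved.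

Step 2
Reactants: 3 S-tert-butyl 5-methylhex-4-enethioate
Product: 4 (Z)-1-(tert-butylsulfanyl)-5-methyl-1-(trimethylsilyloxy)hexa-1,4-diene
Conditions: LiN(iPr)2, THF, −78 °C; then Me3SiCl, −78 °C to 23 °C; non-aqueous work-up
Reagents that add atoms: chlorotrimethylsilane, C[Si](C)(C)Cl
Why: Kinetic enolisation of the thioester and O-silylation (silyl ketene thioacetal formation) should give mainly the Z enolsilane, and either geometry is expected to converge on the same aldol diastereomer in step 3.

Step 3
Reactants: 4 (Z)-1-(tert-butylsulfanyl)-5-methyl-1-(trimethylsilyloxy)hexa-1,4-diene; 5 methyl pyruvate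
Product: 7 methyl (2R,3R)-3-[(tert-butylsulfanyl)carbonyl]-2-hydroxy-2,6-dimethylhept-5-enoate, via aldol trimethylsilyl ether 6 (not isolated)
Conditions: Cu(OTf)2 (10 mol %), (R,R)-tBu-box (11 mol %), THF, −78 °C; then 1 M HCl, THF, 23 °C
Reagents that add atoms: none
Why: Mukaiyama aldol addition to methyl pyruvate held as a bidentate chelate on the chiral divalent copper bis(oxazoline) Lewis acid: the (R,R) ligand should leave the re face of the ketone open (C2 = R, the later C8), the open transition state should give the syn adduct (C3 = R, the later C4), and dilute acid then removes the silyl group of 6.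

Step 4
Reactants: 7 methyl (2R,3R)-3-[(tert-butylsulfanyl)carbonyl]-2-hydroxy-2,6-dimethylhept-5-enoate
Product: 8 (2R,3S)-2-methyl-3-(3-methylbut-2-en-1-yl)butane-1,2,4-triol
Conditions: LiAlH4, THF, 0 °C to 23 °C; aqueous NaOH work-up
Reagents that add atoms: none
Why: Hydride reduction of the thioester and the methyl ester to primary alcohols; hydride addition should outrun enolisation so the centre next to the thioester is kept (its descriptor changes only by priority), and no stereocentre is formed.

Step 5
Reactants: 8 (2R,3S)-2-methyl-3-(3-methylbut-2-en-1-yl)butane-1,2,4-triol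
Product: 9 (2S)-5-methyl-2-[(4R)-2,2,4-trimethyl-1,3-dioxolan-4-yl]hex-4-en-1-ol
Conditions: 2,2-dimethoxypropane, PPTS (cat.), CH2Cl2, 23 °C
Reagents that add atoms: 2,2-dimethoxypropane, COC(C)(C)OC
Why: Acid-catalysed transacetalisation under thermodynamic control should favour the five-membered dioxolane on the tertiary/primary 1,2-diol over the six- and seven-membered alternatives, leaving the C5 hydroxyl free.

Step 6
Reactants: 9 (2S)-5-methyl-2-[(4R)-2,2,4-trimethyl-1,3-dioxolan-4-yl]hex-4-en-1-ol
Product: 10 (4R)-4-[(2R)-1-bromo-5-methylhex-4-en-2-yl]-2,2,4-trimethyl-1,3-dioxolane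
Conditions: CBr4, PPh3, 2,6-lutidine, CH2Cl2, 0 °C
Reagents that add atoms: tetrabromomethane, BrC(Br)(Br)Br
Why: Appel reaction, SN2 displacement of the alkoxyphosphonium group by bromide at the primary carbon under buffered conditions that spare the acetonide; the stereocentres are untouched.

Step 7
Reactants: 10 (4R)-4-[(2R)-1-bromo-5-methylhex-4-en-2-yl]-2,2,4-trimethyl-1,3-dioxolane
Product: 11 (4R)-4-[(2R)-1-bromo-4-chloro-5-methylhex-5-en-2-yl]-2,2,4-trimethyl-1,3-dioxolane (both epimers at the chlorine-bearing carbon)
Conditions: N-chlorosuccinimide, PhSeCl (10 mol %), CH2Cl2, 23 °C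
Reagents that add atoms: N-chlorosuccinimide, O=C1CCC(=O)N1Cl
Why: Selenium-catalysed ene-type allylic chlorination (addition of PhSeCl to the trisubstituted alkene, oxidation at selenium by the N-chloro imide, elimination) should shift the double bond to the terminal position and place chlorine on C2; the new C2 centre forms without control and is erased in step 8.

Step 8
Reactants: 11 (4R)-4-[(2R)-1-bromo-4-chloro-5-methylhex-5-en-2-yl]-2,2,4-trimethyl-1,3-dioxolane
Product: 13 (4R)-2,2,4-trimethyl-4-[(1R)-4-methylcyclohex-3-en-1-yl]-1,3-dioxolane, via allylnickel chloride 12 (not isolated)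
Conditions: Ni(cod)2 (1.2 equiv), THF, 0 °C to 23 °C; then DMF (0.005 M), 50 °C
Reagents that add atoms: none
Why: Proposed new method: zerovalent nickel should add oxidatively to the allylic C–Cl bond of both C2 epimers of 11 to give one 1-alkyl-2-methyl-π-allylnickel chloride 12, and in DMF this should couple with the tethered primary bromide by the radical-chain path known for such complexes (bromine abstraction at C5 by an odd-electron nickel species, recombination of the C5 radical with the allylnickel centre of its own molecule, reductive elimination from trivalent nickel), forming the C5–C6 bond. The closest known reaction type is the intermolecular coupling of π-allylnickel halides with alkyl bromides and iodides in DMF (and its catalytic reductive allyl–alkyl variants), which joins the alkyl group to the less substituted allyl terminus; the intramolecular, ring-closing use is the new element. The cyclohexene closes at the unsubstituted terminus C6 so that all three allyl carbons become ring members (endo mode with respect to the allyl unit, through a seven-membered nickelacycle), the only alternative, bonding at C2, being a strained vinylcyclobutane. No stereocentre is created: C4 and C8 are spectators and the uncontrolled C2 centre is erased in the planar allyl unit, so the closure is stereoconvergent, the cis allyl geometry needed for the ring being reachable by π–σ–π isomerisation through the C2-bound σ-allyl form. The step needs terminus selectivity (C6 over C2), secured by ring size, and intra- over intermolecular coupling, secured by forming 12 completely before DMF is added and by high dilution; it leaves the double bond at C1=C2, where the two ring bromine atoms are required.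

Step 9
Reactants: 13 (4R)-2,2,4-trimethyl-4-[(1R)-4-methylcyclohex-3-en-1-yl]-1,3-dioxolane
Product: 14 (2R)-2-[(1R)-4-methylcyclohex-3-en-1-yl]propane-1,2-diol
Conditions: AcOH/H2O (4:1), 40 °C
Reagents that add atoms: none
Why: Acid-catalysed acetal hydrolysis under conditions mild enough to leave the trisubstituted ring alkene alone; both C–O bonds at the stereocentre stay intact.

Step 10
Reactants: 14 (2R)-2-[(1R)-4-methylcyclohex-3-en-1-yl]propane-1,2-diol
Product: 15 (2R)-2-methyl-2-[(1R)-4-methylcyclohex-3-en-1-yl]oxirane
Conditions: NaH, 1-(p-tolylsulfonyl)imidazole, THF, 0 °C to 23 °C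
Reagents that add atoms: none
Why: Selective sulfonylation of the primary alkoxide followed by intramolecular Williamson-type closure (3-exo-tet) by the tertiary alkoxide; the C8–O bond is never broken, so C8 keeps its configuration.

Step 11
Reactants: 15 (2R)-2-methyl-2-[(1R)-4-methylcyclohex-3-en-1-yl]oxirane
Product: 16 (2R)-2-[(1R,3S,4S)-3,4-dibromo-4-methylcyclohexyl]-2-methyloxirane
Conditions: Br2 (1.0 equiv), NaHCO3 (solid), CH2Cl2, −78 °C
Reagents that add atoms: bromine, BrBr
Why: Electrophilic anti addition of bromine: the bromonium ion on the face opposite the equatorial C4 substituent should be opened trans-diaxially by bromide at the tertiary carbon C1 (Markovnikov), which sets C1 (S) and C2 (S) relative to C4.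

Step 12
Reactants: 16 (2R)-2-[(1R,3S,4S)-3,4-dibromo-4-methylcyclohexyl]-2-methyloxirane
Product: 18 (1S,2S,4R)-1,2-dibromo-4-[(2R)-1,2-dibromopropan-2-yl]-1-methylcyclohexane, via bromohydrin 17 (not isolated)
Conditions: LiBr, AcOH, THF, 23 °C; evaporate; then HBr (33% in AcOH), CH2Cl2, 0 °C
Reagents that add atoms: lithium bromide, [Li+].[Br-]; hydrogen bromide, Br
Why: Bromide should open the 2,2-disubstituted epoxide by SN2 at the CH2 carbon (C8–O untouched), and HBr should then replace the tertiary hydroxyl by bromine with retention through neighbouring-group participation of the C9 bromine (bromonium ion opened at the tertiary carbon), which fixes C8 as R.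

**Compound list**
1 | 5-methylhex-4-enoic acid | CC(C)=CCCC(=O)O | starting material
2 | 2-methylpropane-2-thiol | CC(C)(C)S | starting material
3 | S-tert-butyl 5-methylhex-4-enethioate | CC(C)=CCCC(=O)SC(C)(C)C | intermediate
4 | (Z)-1-(tert-butylsulfanyl)-5-methyl-1-(trimethylsilyloxy)hexa-1,4-diene | CC(C)=CC/C=C(/O[Si](C)(C)C)SC(C)(C)C | intermediate
5 | methyl pyruvate | CC(=O)C(=O)OC | starting material
6 | methyl (2R,3R)-3-[(tert-butylsulfanyl)carbonyl]-2,6-dimethyl-2-(trimethylsilyloxy)hept-5-enoate (aldol trimethylsilyl ether, not isolated) | C[C@](O[Si](C)(C)C)(C(=O)OC)[C@H](C(=O)SC(C)(C)C)CC=C(C)C | intermediate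
7 | methyl (2R,3R)-3-[(tert-butylsulfanyl)carbonyl]-2-hydroxy-2,6-dimethylhept-5-enoate | C[C@](O)(C(=O)OC)[C@H](C(=O)SC(C)(C)C)CC=C(C)C | intermediate
8 | (2R,3S)-2-methyl-3-(3-methylbut-2-en-1-yl)butane-1,2,4-triol | C[C@](O)(CO)[C@H](CO)CC=C(C)C | intermediate
9 | (2S)-5-methyl-2-[(4R)-2,2,4-trimethyl-1,3-dioxolan-4-yl]hex-4-en-1-ol | C[C@@]1(OC(C)(C)OC1)[C@H](CO)CC=C(C)C | intermediate
10 | (4R)-4-[(2R)-1-bromo-5-methylhex-4-en-2-yl]-2,2,4-trimethyl-1,3-dioxolane | C[C@@]1(OC(C)(C)OC1)[C@H](CBr)CC=C(C)C | intermediate
11 | (4R)-4-[(2R)-1-bromo-4-chloro-5-methylhex-5-en-2-yl]-2,2,4-trimethyl-1,3-dioxolane, both epimers at the C–Cl carbon | C[C@@]1(OC(C)(C)OC1)[C@H](CBr)CC(Cl)C(C)=C | intermediate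
12 | chloro[1-alkyl-2-methyl-π-allyl]nickel complex of 11 (chloride-bridged dimer; drawn as the C6-bound σ-allyl form, not isolated) | C[C@@]1(OC(C)(C)OC1)[C@H](CBr)CC=C(C)C[Ni]Cl | intermediate
13 | (4R)-2,2,4-trimethyl-4-[(1R)-4-methylcyclohex-3-en-1-yl]-1,3-dioxolane | C[C@@]1(OC(C)(C)OC1)[C@@H]2CCC(C)=CC2 | intermediate
14 | (2R)-2-[(1R)-4-methylcyclohex-3-en-1-yl]propane-1,2-diol | C[C@](O)(CO)[C@@H]1CCC(C)=CC1 | intermediate
15 | (2R)-2-methyl-2-[(1R)-4-methylcyclohex-3-en-1-yl]oxirane | C[C@]1(CO1)[C@@H]2CCC(C)=CC2 | intermediate
16 | (2R)-2-[(1R,3S,4S)-3,4-dibromo-4-methylcyclohexyl]-2-methyloxirane | C[C@]1(CO1)[C@@H]2CC[C@](C)(Br)[C@@H](Br)C2 | intermediate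
17 | (2R)-1-bromo-2-[(1R,3S,4S)-3,4-dibromo-4-methylcyclohexyl]propan-2-ol (not isolated) | C[C@](O)(CBr)[C@@H]1CC[C@](C)(Br)[C@@H](Br)C1 | intermediate
18 | (1S,2S,4R)-1,2-dibromo-4-[(2R)-1,2-dibromopropan-2-yl]-1-methylcyclohexane | C[C@](Br)(CBr)[C@@H]1CC[C@](C)(Br)[C@@H](Br)C1 | target

**Summary**
Total step count: 12. Longest linear sequence: 12 steps (1 to 18).

**Steps most likely to fail**

Step 8 (carries the label "Proposed new method:"). What may go wrong: capture of the C5 radical by a nickel centre of another molecule (oligomer formation), β-hydride loss from the alkylnickel intermediate, or reduction of the allylnickel unit instead of ring-closing reductive elimination. The fallback uses known radical allyl-transfer chemistry, sets out from 10 and comes back at 13. Finkelstein exchange of 10 (NaI, acetone) should give (4R)-4-[(2R)-1-iodo-5-methylhex-4-en-2-yl]-2,2,4-trimethyl-1,3-dioxolane F1. Addition of PhSCl to its trisubstituted double bond (CH2Cl2, −78 °C) and dehydrochlorination of the adduct (Et3N, DMF, 40 °C) should give the allylic sulfide (4R)-4-[(2R)-1-iodo-5-methyl-4-(phenylsulfanyl)hex-5-en-2-yl]-2,2,4-trimethyl-1,3-dioxolane F2. Irradiation with Bu3SnSnBu3 (benzene, 80 °C, 0.005 M) should generate the C5 radical by iodine abstraction; it adds in 6-endo fashion to the CH2 terminus of the 2-methylallyl sulfide and expels a phenylthiyl radical (intramolecular SH2' allyl transfer), forming the same C5–C6 bond and giving 13.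

Step 12. What may go wrong: loss of configurational fidelity at C8 during the OH → Br exchange, either by ionisation to an open tertiary cation or by opening of the bromonium ion at its CH2 end. The fallback sets out from 16 and comes back at 18 directly: treatment of 16 with Ph3PBr2 (CH2Cl2, −20 °C to 23 °C), the known deoxygenative conversion of epoxides into vicinal dibromides. Bromide opens the phosphorus-activated epoxide at CH2 and the tertiary oxyphosphonium group then leaves with assistance of that bromine, in an aprotic medium at low temperature without free HBr. No new compound lies on the way (entry F0).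

Step 7. What may go wrong: the selenium cycle stopping at the addition stage or giving vinylic or doubly chlorinated material, and cleavage of the acetonide by traces of HCl. The fallback sets out from 10 and comes back at 11. Epoxidation of the trisubstituted alkene (mCPBA, NaHCO3, CH2Cl2, 0 °C) should give (4R)-4-[(2R)-1-bromo-3-(3,3-dimethyloxiran-2-yl)propan-2-yl]-2,2,4-trimethyl-1,3-dioxolane F3. Base-induced isomerisation of this epoxide with diethylaluminium 2,2,6,6-tetramethylpiperidide (Et2AlNC9H18, benzene, 0 °C) should give the allylic alcohol with a terminal methylene group, (5R)-6-bromo-2-methyl-5-[(4R)-2,2,4-trimethyl-1,3-dioxolan-4-yl]hex-1-en-3-ol F4. MsCl, LiCl and 2,4,6-collidine in DMF at 0 °C should then give chloride 11; an allylically transposed chloride would serve equally in step 8, since both isomers lead to the same allylnickel complex.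

Further compounds
F1 | step 8 | (4R)-4-[(2R)-1-iodo-5-methylhex-4-en-2-yl]-2,2,4-trimethyl-1,3-dioxolane | C[C@@]1(OC(C)(C)OC1)[C@H](CI)CC=C(C)C
F2 | step 8 | (4R)-4-[(2R)-1-iodo-5-methyl-4-(phenylsulfanyl)hex-5-en-2-yl]-2,2,4-trimethyl-1,3-dioxolane, both epimers at the C–S carbon | C[C@@]1(OC(C)(C)OC1)[C@H](CI)CC(Sc2ccccc2)C(C)=C
F0 | step 12 | none | none
F3 | step 7 | (4R)-4-[(2R)-1-bromo-3-(3,3-dimethyloxiran-2-yl)propan-2-yl]-2,2,4-trimethyl-1,3-dioxolane, both epoxide epimers | C[C@@]1(OC(C)(C)OC1)[C@H](CBr)CC2OC2(C)C
F4 | step 7 | (5R)-6-bromo-2-methyl-5-[(4R)-2,2,4-trimethyl-1,3-dioxolan-4-yl]hex-1-en-3-ol, both carbinol epimers | C[C@@]1(OC(C)(C)OC1)[C@H](CBr)CC(O)C(C)=C
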